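Per cent of the substrate charged is the unit in which the charge shows: at 3.00 d the target reads 14.2% in Saturday's run from 0.14 M, but 11.1% in Friday's run from 0.22 M.

| setting | Saturday's | Friday's | flask |
|---|---|---|---|
| substrate | 0.14 M | 0.22 M | 0.10 M |
| remark | run made earlier | run made earlier |  |
| time |  |  | 2.5 d |

- Saturday's (time / d: intermediate C / %, target / %): 0.0556: 4.0, 6.9; 0.125: 6.4, 11.9; 0.208: 6.3, 13.4; 0.417: 6.7, 14.0; 0.833: 5.7, 13.7; 1.67: 3.8, 14.2; 3.00: 2.8, 14.2
- Friday's (time / d: intermediate C / %, target / %): 0.0556: 3.2, 5.4; 0.125: 5.0, 9.0; 0.208: 5.7, 10.4; 0.417: 5.6, 10.1; 0.833: 4.1, 10.9; 1.67: 3.0, 11.2; 3.00: 1.9, 11.1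

(readings scatter by 0.3 percentage points)

- percentages count the substrate that a species holds: one homo dimer counts as two
- what was read earlier has a scatter of 0.3 percentage points, one standard deviation
- candidate steps: substrate -> intermediate A; substrate -> intermediate B; intermediate B -> intermediate C; intermediate A -> target; intermediate B -> intermediate D; intermediate C <-> intermediate D; 2 substrate -> homo dimer

- the moment within 2.5 d at which there is most intermediate C
- the amount of intermediate C, in percent of the substrate charged, at that time
- earliest time at which at least nineteen twentieths of that best amount are there, in d
- latest time at which they still are, in d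

Two limiting flasks can be solved in the head. With the first-order steps out of substrate far ahead of dimerisation, each product keeps a fixed percentage at any charge, so the exponent on the charge is 0. With dimerisation far ahead, the first-order share falls close to inversely with the charge, so the exponent is near 1. Dimerisation goes with [substrate] squared and the first-order steps with [substrate], so their ratio, a selectivity factor, drifts down as substrate is used, and a real flask lies between the limits.

The two target readings give 0.545 for the charge exponent, the fall in ln(percentage) per unit rise in ln(starting [substrate]). Going from Saturday's charge to 0.10 M multiplies a percentage by 1.20. Intermediate C also descends from a first-order step, so I scale Saturday's highest reading, 6.7%, to 8.05%. Saturday's readings of intermediate C stay within about their scatter from 0.125 d to 0.417 d, so I place the peak in that span and no closer.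

The forecast gives 7.7% at 0.3 d, open from 0.16 d to 0.55 d, on the ground that “a second-order loss, dimerisation, competes with first-order substrate consumption”. Its height lies below mine.

The flask gives 8.36% at 0.247 d, open from 0.152 d to 0.427 d.

    substrate → intermediate A (k = 0.00400 min⁻¹)
    substrate → intermediate B (k = 0.00470 min⁻¹)
    intermediate B → intermediate C (k = 0.0130 min⁻¹)
    intermediate A → target (k = 0.0230 min⁻¹)
    intermediate B → intermediate D (k = 0.0150 min⁻¹)
    intermediate C ⇌ intermediate D (K = 21.0, k = 3.50 × 10⁻⁴ min⁻¹)
    2 substrate → homo dimer (k = 0.200 M⁻¹ min⁻¹)

The forecast's window shuts later than the flask's, while its height stands within the margin. In this flask, taking away the step between intermediate C and intermediate D, both ways, moves the moment of most intermediate C from 0.247 d to 2.45 d, the largest single effect on that moment among the steps taken away. Carried from this flask to the neighbour with 0.40 M of substrate, the charge exponent gives a peak of 3.93%. The neighbour's peak is lower than that, 3.62%, which reads as a charge exponent of 0.602.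

(The readings come from a simulation for an exercise; scatter was added.)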